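How much target stands in the flask at 50 min, and how much starting material has reacted by then? To answer, first find which concentration sets the rate.

the same everywhere: starting material 0.050 M
- maple: reagent in the second phase 1.5 equiv; protic impurity 0.017 M; run made earlier
- oak: reagent in the second phase 1.5 equiv; protic impurity 0.038 M; run made earlier
- alder: reagent in the second phase 2.2 equiv; protic impurity 0.025 M; run made earlier
- flask: reagent in the second phase 1.50 equiv; protic impurity 0.0250 M; time 50 min; volume of the second phase over the first 0.25

| run | time / min | target / % | starting material / % |
|---|---|---|---|
| maple | 3.00 | 2.9 | 96.4 |
| maple | 5.00 | 7.9 | 93.3 |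
| maple | 8.00 | 11.6 | 85.9 |
| maple | 15.0 | 22.6 | 71.7 |
| maple | 25.0 | 30.3 | 55.6 |
| maple | 40.0 | 33.1 | 43.9 |
| oak | 6.00 | 6.4 | 93.8 |
| oak | 12.0 | 14.1 | 84.1 |
| oak | 20.0 | 20.5 | 75.4 |
| oak | 25.0 | 23.9 | 70.1 |
| oak | 30.0 | 27.0 | 65.4 |
| oak | 40.0 | 29.1 | 58.5 |
| alder | 3.00 | 4.6 | 96.5 |
| alder | 6.00 | 11.0 | 87.5 |
| alder | 12.0 | 23.6 | 70.6 |
| alder | 20.0 | 32.0 | 51.8 |
| alder | 40.0 | 31.4 | 28.4 |

(scatter of a reading: 0.5 percentage points)

- in the second phase: reagent in the second phase; everything else is in the first
- charges count per volume of the first phase; a concentration in a rate is the amount of a species over the volume of its own phase; every rate counts per litre of the first phase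
- the earlier runs hold the two phases in the same ratio of volumes as the flask asked about

* the target standing at 50 min, as a percentage of the starting material charged
* part of the starting material charged that has reacted at 50 min

In the runs, the first-order constant of the starting material follows the spare reagent, meaning reagent charged minus protic impurity charged, per volume of the first phase 0.0500 M. The flask has the value just printed, and maple has 0.0580 M. Take ln of the fall in starting material up to 40.0 min and divide by time and spare reagent. Maple gives 0.00591 /M/s, oak 0.00604 /M/s and alder 0.00617 /M/s. These readings nearly agree, so I use spare reagent as an empirical scale for the runs up to their last readings, not as a concentration in the rate law.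

Now build the flask. With the main step by itself and the whole reagent charge working, 26.4% of the starting material remains, so the target is 73.6%. Add the impurity, which takes its own amount of reagent, and the spare reagent leaves 41.2%, with target 58.8%. Then add the rest, since reagent gets used and target is lost. Maple's last stretch gives a lower constant, 0.00453 /M/s. Using it for the flask's last 10.0 min, I commit to 57.1% reacted. Alder's target flattens from 32.0% to 31.4%, and maple stands at 33.1%, so I put the target near that last figure.

The forecast says 32.3% and 56.5%, slightly below my conversion: “Target is near its plateau, with formation roughly balancing loss”.

The flask gives 33.2% of target with 55.5% reacted.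

    reagent in the reaction phase ⇌ reagent in the second phase, rate k1*([reagent in the reaction phase] - [reagent in the second phase]/K1) per volume of the first phase (partition coefficient = 2.30, kL = 9.70 × 10⁻⁴ /s)
    starting material + reagent in the reaction phase → target (k = 0.0240 /M/s)
    reagent in the reaction phase + target → over-reaction product (k = 0.0290 /M/s)
    reagent in the reaction phase + protic impurity → quenched reagent (k = 0.210 /M/s)

The largest single effect on the flask's target is the over-reaction of target with reagent in the reaction phase: without that step the target stands at 63.1% instead of 33.2%. At 50.0 min the flask holds 0.084% of its impurity charge, so the charged spare reagent of 0.0500 M counts what the impurity left for the other steps. The neighbour with 0.062 M of impurity has 0.0130 M spare, so the maple constant leaves 79.4% of its starting material, and that neighbour holds 74.6%.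

The runs are calculated for an exercise, and the scatter is random.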